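**Plan**
1. Retrosynthetic cuts, in order: the sixteen O–benzyl bonds; the interflavan C4–C8 bond (upper flavan-4-yl cation plus ring D of benzylated EGCG, which is itself cut at its gallate ester back to penta-O-benzyl-epigallocatechin); the upper C3–O gallate ester; then, in one operation, O1–C8a and C2–C3 of the upper ring C, which leaves a ring A fluoro ketone and tri-O-benzylgallaldehyde.
2. Enabling feature: in the upper unit C4 is the benzylic carbon that joins C3 to the phloroglucinol ring A. Carried as a ketone, it makes C3 the nucleophilic carbon of an enol silane and, being ortho to C8a, activates a C8a–F bond for addition–elimination by the C2 oxygen. A MOM cap on O3 leaves O1 as the only oxygen able to close the six-membered ring C.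
3. Forward order: ring A fluoro ketone → enol silane → ring C by aldol and ring closure with the aldehyde that brings ring B → C4 ketone turned into a 4β-methoxy leaving group and O3 galloylated → C4 cation joined to C8 of octa-O-benzyl-EGCG (made from (−)-epigallocatechin by phenol benzylation and galloylation) → hydrogenolysis.
4. Stereochemistry: C2 and C3 (2,3-cis) from the catalyst-controlled syn aldol of the key step; C4 (4β, 3,4-trans) from attack anti to the pseudoaxial C3 ester; the lower unit (2R,3R) from natural (−)-epigallocatechin.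

Key step: step 4

Remark: the target is read as (−)-EGCG-(4β→8)-(−)-EGCG (upper unit 2R,3R,4R; lower unit 2R,3R); simple reagents that add atoms (BnOH, BnBr, Me3SiCl, MeOH, water) are named on their line and not numbered.

**Step 1**
Reactants: 1 2,4,6-trifluorobenzonitrile
Product: 2 2,4-bis(benzyloxy)-6-fluorobenzonitrile
Conditions: BnOH (2.05 equiv), NaH (2.1 equiv), THF, 0 → 25 °C
Reagents that add atoms: benzyl alcohol, OCc1ccccc1
Why: Two successive SNAr displacements by sodium benzyloxide at the fluorines para and ortho to the nitrile, each new alkoxy group deactivating the ring so that the third fluorine (the later C8a–F) should survive.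

**Step 2**
Reactants: 2 2,4-bis(benzyloxy)-6-fluorobenzonitrile; 3 tributyl[(methoxymethoxy)methyl]stannane
Product: 6 1-[2,4-bis(benzyloxy)-6-fluorophenyl]-2-(methoxymethoxy)ethan-1-one, via alkoxymethyllithium 4 (not isolated), via N-lithio ketimine 5 (not isolated)
Conditions: 3, n-BuLi, THF, −78 °C; then 2, −78 → −40 °C; then 1 M aq. HCl, THF, 25 °C
Reagents that add atoms: water, O
Why: Tin–lithium exchange gives the α-alkoxymethyllithium, which adds once to the nitrile at low temperature (faster than attack at C–F), and the N-lithio ketimine is hydrolysed to the ketone on acidic work-up (organolithium addition to a nitrile).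

**Step 3**
Reactants: 6 1-[2,4-bis(benzyloxy)-6-fluorophenyl]-2-(methoxymethoxy)ethan-1-one
Product: 7 {[(Z)-1-[2,4-bis(benzyloxy)-6-fluorophenyl]-2-(methoxymethoxy)ethenyl]oxy}trimethylsilane
Conditions: LiN(SiMe3)2, Me3SiCl, THF, −78 °C
Reagents that add atoms: chlorotrimethylsilane, C[Si](C)(C)Cl
Why: Kinetic enolisation with lithium chelated between the enolate and MOM oxygens should give the Z enolate, which Me3SiCl traps on oxygen (silyl enol ether formation); the geometry is not critical because the aldol that follows is stereoconvergent.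

**Step 4**
Reactants: 7 {[(Z)-1-[2,4-bis(benzyloxy)-6-fluorophenyl]-2-(methoxymethoxy)ethenyl]oxy}trimethylsilane; 8 3,4,5-tris(benzyloxy)benzaldehyde
Product: 10 (2R,3S)-5,7-bis(benzyloxy)-3-(methoxymethoxy)-2-[3,4,5-tris(benzyloxy)phenyl]chroman-4-one, via silyl aldol 9 (not isolated)
Conditions: acyloxyborane made in situ from (2S,3S)-2-O-(2,6-diisopropoxybenzoyl)tartaric acid and BH3·THF (10 mol%), EtCN, −78 °C; then Bu4N[Ph3SiF2] (20 mol%), THF, −78 → 0 °C
Reagents that add atoms: none
Why: The boron Lewis acid binds the aldehyde and the enol silane attacks its Si face through an open, extended transition state, C3 bonding to C2 with silyl transfer to O1 to give the syn O-silyl aldol 9; fluoride then strips the silyl group from O1 and the alkoxide adds to C8a, ortho to the C4 carbonyl, giving a cyclohexadienyl anion delocalised into that carbonyl which expels fluoride, so that fluoride carries the chain and the net by-product is Me3SiF. The closest known reaction types are the chiral acyloxyborane-catalysed Mukaiyama aldol of aryl ketone enol silanes with aromatic aldehydes and the fluoride-triggered SNAr etherification of silyl ethers with ortho-acyl fluoroarenes. Ring C is the only ring closed, by attack of O1 on the aromatic carbon C8a in an addition–elimination that is formally 6-endo-trig, since the C8a–C4a bond of the vinylogous β-fluoro enone lies inside the new ring. C2 (R) is set by the catalyst, the (2S,3S)-tartrate-derived borane being expected to direct attack to the Si face because its (2R,3R) antipode is known to favour the Re face; C3 (S) follows from the simple syn diastereoselection of the open transition state for either enol geometry, and because O1 is retained in the ring closure the syn aldol maps onto the 2,3-cis flavanone. The step needs chemoselectivity between the two oxygens and kinetic control at C3: O3 is capped as a MOM ether so that only O1 can attack (no five-membered benzofuranone), ring A carries a single C–F bond, and the substoichiometric, non-basic fluoride at low temperature should keep the alkoxide concentration too low for retro-aldol cleavage or epimerisation of the 2,3-cis product.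

**Step 5**
Reactants: 10 (2R,3S)-5,7-bis(benzyloxy)-3-(methoxymethoxy)-2-[3,4,5-tris(benzyloxy)phenyl]chroman-4-one
Product: 11 (2R,3R,4R)-5,7-bis(benzyloxy)-3-(methoxymethoxy)-2-[3,4,5-tris(benzyloxy)phenyl]chroman-4-ol
Conditions: NaBH4, CeCl3·7H2O, MeOH–THF, −20 °C
Reagents that add atoms: none
Why: Luche reduction, in which the cerium-activated, weakly basic hydride should reduce the aryl ketone before C3 can epimerise and is expected to add anti to the pseudoaxial C3 oxygen to give mainly the all-cis alcohol, a centre that is erased again in step 6.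

**Step 6**
Reactants: 11 (2R,3R,4R)-5,7-bis(benzyloxy)-3-(methoxymethoxy)-2-[3,4,5-tris(benzyloxy)phenyl]chroman-4-ol
Product: 12 (2R,3R,4S)-5,7-bis(benzyloxy)-4-methoxy-2-[3,4,5-tris(benzyloxy)phenyl]chroman-3-ol
Conditions: HCl (0.5 M in MeOH), CH2Cl2, 0 → 25 °C
Reagents that add atoms: methanol, CO
Why: Acid-catalysed transacetalisation frees O3 while the C4 alcohol ionises to the benzylic cation stabilised by the ring A oxygens and is captured by methanol trans to the C3 oxygen (SN1 solvolysis), which should give the 4β-methoxy leaving group.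

**Step 7**
Reactants: 12 (2R,3R,4S)-5,7-bis(benzyloxy)-4-methoxy-2-[3,4,5-tris(benzyloxy)phenyl]chroman-3-ol; 13 3,4,5-tris(benzyloxy)benzoic acid
Product: 14 (2R,3R,4S)-5,7-bis(benzyloxy)-4-methoxy-2-[3,4,5-tris(benzyloxy)phenyl]chroman-3-yl 3,4,5-tris(benzyloxy)benzoate
Conditions: EDC·HCl, DMAP, CH2Cl2, 25 °C
Reagents that add atoms: none
Why: Steglich esterification of the pseudoaxial secondary C3 alcohol, under which the 4-methoxy group and the benzyl ethers are inert.

**Step 8**
Reactants: 15 (−)-epigallocatechin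
Product: 16 (2R,3R)-5,7-bis(benzyloxy)-2-[3,4,5-tris(benzyloxy)phenyl]chroman-3-ol (penta-O-benzyl-epigallocatechin)
Conditions: BnBr (5.5 equiv), K2CO3, degassed DMF, 0 → 25 °C, argon
Reagents that add atoms: benzyl bromide, BrCc1ccccc1
Why: Williamson etherification in which the carbonate deprotonates only the five phenols and not the much less acidic secondary C3 alcohol, so that O3 stays free, while the mild base, low temperature and exclusion of air should spare the C2 centre and the oxidation-prone pyrogallol ring.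

**Step 9**
Reactants: 16 penta-O-benzyl-epigallocatechin; 13 3,4,5-tris(benzyloxy)benzoic acid
Product: 17 (2R,3R)-5,7-bis(benzyloxy)-2-[3,4,5-tris(benzyloxy)phenyl]chroman-3-yl 3,4,5-tris(benzyloxy)benzoate (octa-O-benzyl-EGCG)
Conditions: EDC·HCl, DMAP, CH2Cl2, 25 °C
Reagents that add atoms: none
Why: Steglich esterification of the single free, pseudoaxial C3 alcohol with the benzylated gallic acid, which touches neither stereocentre and installs the lower gallate under neutral conditions.

**Step 10**
Reactants: 14 (2R,3R,4S)-5,7-bis(benzyloxy)-4-methoxy-2-[3,4,5-tris(benzyloxy)phenyl]chroman-3-yl 3,4,5-tris(benzyloxy)benzoate; 17 octa-O-benzyl-EGCG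
Product: 18 hexadeca-O-benzylrhodisin [per-O-benzyl EGCG-(4β→8)-EGCG; upper unit 2R,3R,4R; lower unit 2R,3R]
Conditions: Me3SiOSO2CF3 (0.3 equiv), 17 (3 equiv), CH2Cl2, 4 Å MS, −78 → −40 °C
Reagents that add atoms: none
Why: The silyl triflate ionises the C4 methoxy group and the benzylic cation, shielded on one face by the pseudoaxial C3 ester (which may bridge to C4), is attacked from the opposite face by C8 of ring D, the most nucleophilic and least hindered position of the excess nucleophile (Friedel–Crafts alkylation), which should set C4 as 4β (3,4-trans).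

**Step 11**
Reactants: 18 hexadeca-O-benzylrhodisin
Product: 19 rhodisin
Conditions: H2 (1 atm), Pd(OH)2/C, THF–MeOH–H2O, 25 °C
Reagents that add atoms: none
Why: Hydrogenolysis of all sixteen benzyl ethers under neutral conditions, which should leave the two gallate esters, the interflavan bond and all five stereocentres untouched.

**Compound list**
1 | 2,4,6-trifluorobenzonitrile | N#Cc1c(F)cc(F)cc1F | starting material
2 | 2,4-bis(benzyloxy)-6-fluorobenzonitrile | N#Cc1c(F)cc(OCc2ccccc2)cc1OCc1ccccc1 | intermediate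
3 | tributyl[(methoxymethoxy)methyl]stannane | CCCC[Sn](CCCC)(CCCC)COCOC | starting material
4 | (methoxymethoxy)methyllithium | [Li]COCOC | intermediate
5 | N-lithio ketimine of 6 | [Li]N=C(COCOC)c1c(F)cc(OCc2ccccc2)cc1OCc1ccccc1 | intermediate
6 | 1-[2,4-bis(benzyloxy)-6-fluorophenyl]-2-(methoxymethoxy)ethan-1-one | COCOCC(=O)c1c(F)cc(OCc2ccccc2)cc1OCc1ccccc1 | intermediate
7 | {[(Z)-1-[2,4-bis(benzyloxy)-6-fluorophenyl]-2-(methoxymethoxy)ethenyl]oxy}trimethylsilane | COCO/C=C(\O[Si](C)(C)C)c1c(F)cc(OCc2ccccc2)cc1OCc1ccccc1 | intermediate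
8 | 3,4,5-tris(benzyloxy)benzaldehyde | O=Cc1cc(OCc2ccccc2)c(OCc2ccccc2)c(OCc2ccccc2)c1 | starting material
9 | (2S,3R)-1-[2,4-bis(benzyloxy)-6-fluorophenyl]-2-(methoxymethoxy)-3-[3,4,5-tris(benzyloxy)phenyl]-3-[(trimethylsilyl)oxy]propan-1-one (syn) | COCO[C@@H]([C@H](O[Si](C)(C)C)c1cc(OCc2ccccc2)c(OCc2ccccc2)c(OCc2ccccc2)c1)C(=O)c1c(F)cc(OCc2ccccc2)cc1OCc1ccccc1 | intermediate
10 | (2R,3S)-5,7-bis(benzyloxy)-3-(methoxymethoxy)-2-[3,4,5-tris(benzyloxy)phenyl]chroman-4-one (2,3-cis) | COCO[C@@H]1C(=O)c2c(OCc3ccccc3)cc(OCc3ccccc3)cc2O[C@@H]1c1cc(OCc2ccccc2)c(OCc2ccccc2)c(OCc2ccccc2)c1 | intermediate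
11 | (2R,3R,4R)-5,7-bis(benzyloxy)-3-(methoxymethoxy)-2-[3,4,5-tris(benzyloxy)phenyl]chroman-4-ol (all-cis) | COCO[C@@H]1[C@H](O)c2c(OCc3ccccc3)cc(OCc3ccccc3)cc2O[C@@H]1c1cc(OCc2ccccc2)c(OCc2ccccc2)c(OCc2ccccc2)c1 | intermediate
12 | (2R,3R,4S)-5,7-bis(benzyloxy)-4-methoxy-2-[3,4,5-tris(benzyloxy)phenyl]chroman-3-ol (2,3-cis-3,4-trans) | O[C@@H]1[C@@H](OC)c2c(OCc3ccccc3)cc(OCc3ccccc3)cc2O[C@@H]1c1cc(OCc2ccccc2)c(OCc2ccccc2)c(OCc2ccccc2)c1 | intermediate
13 | 3,4,5-tris(benzyloxy)benzoic acid | OC(=O)c1cc(OCc2ccccc2)c(OCc2ccccc2)c(OCc2ccccc2)c1 | starting material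
14 | (2R,3R,4S)-5,7-bis(benzyloxy)-4-methoxy-2-[3,4,5-tris(benzyloxy)phenyl]chroman-3-yl 3,4,5-tris(benzyloxy)benzoate | O=C(O[C@@H]1[C@@H](OC)c2c(OCc3ccccc3)cc(OCc3ccccc3)cc2O[C@@H]1c1cc(OCc2ccccc2)c(OCc2ccccc2)c(OCc2ccccc2)c1)c1cc(OCc2ccccc2)c(OCc2ccccc2)c(OCc2ccccc2)c1 | intermediate
15 | (−)-epigallocatechin, (2R,3R) | O[C@@H]1Cc2c(O)cc(O)cc2O[C@@H]1c1cc(O)c(O)c(O)c1 | starting material
16 | penta-O-benzyl-epigallocatechin, (2R,3R)-5,7-bis(benzyloxy)-2-[3,4,5-tris(benzyloxy)phenyl]chroman-3-ol | O[C@@H]1Cc2c(OCc3ccccc3)cc(OCc3ccccc3)cc2O[C@@H]1c1cc(OCc2ccccc2)c(OCc2ccccc2)c(OCc2ccccc2)c1 | intermediate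
17 | octa-O-benzyl-EGCG, (2R,3R) | O=C(O[C@@H]1Cc2c(OCc3ccccc3)cc(OCc3ccccc3)cc2O[C@@H]1c1cc(OCc2ccccc2)c(OCc2ccccc2)c(OCc2ccccc2)c1)c1cc(OCc2ccccc2)c(OCc2ccccc2)c(OCc2ccccc2)c1 | intermediate
18 | hexadeca-O-benzylrhodisin, upper unit (2R,3R,4R), lower unit (2R,3R), 4β→8 | O=C(O[C@@H]1[C@@H](c2c(OCc3ccccc3)cc(OCc3ccccc3)c3c2O[C@H](c2cc(OCc4ccccc4)c(OCc4ccccc4)c(OCc4ccccc4)c2)[C@H](OC(=O)c2cc(OCc4ccccc4)c(OCc4ccccc4)c(OCc4ccccc4)c2)C3)c2c(OCc3ccccc3)cc(OCc3ccccc3)cc2O[C@@H]1c1cc(OCc2ccccc2)c(OCc2ccccc2)c(OCc2ccccc2)c1)c1cc(OCc2ccccc2)c(OCc2ccccc2)c(OCc2ccccc2)c1 | intermediate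
19 | rhodisin | O=C(O[C@@H]1[C@@H](c2c(O)cc(O)c3c2O[C@H](c2cc(O)c(O)c(O)c2)[C@H](OC(=O)c2cc(O)c(O)c(O)c2)C3)c2c(O)cc(O)cc2O[C@@H]1c1cc(O)c(O)c(O)c1)c1cc(O)c(O)c(O)c1 | target

**Count**
Total steps: 11. Longest linear sequence: 9 steps (steps 1–7, 10 and 11); steps 8 and 9 are the two-step side branch to the lower unit.

**Steps most likely to fail**

1. Step 4. The alkoxide freed at O1 may undergo retro-aldol cleavage or epimerise C3 before or after ring closure, and the α-alkoxy enol silane may be attacked with insufficient facial control; either process erodes the 2,3-cis relationship and the enantiopurity. Fallback: the upper electrophile is made by semisynthesis instead of ring construction. Setting out from 16, benzylic oxidation at C4 with DDQ in CH2Cl2 containing methanol (a known C–H oxidation of benzylated flavan-3-ols with a free 3-hydroxyl, the C4 cation being trapped trans to O3) should give 12 directly. This makes no new compound (F0), and the route resumes at 12 with step 7.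

2. Step 10. The cation from 14 may alkylate ring A of a second molecule of 14 (self-condensation to oligomers) or attack C6 instead of C8 of 17. Fallback: block the competing nucleophilic site of the electrophile. Setting out from 14, bromination with N-bromosuccinimide in CH2Cl2 at low temperature should give the 8-bromo electrophile F1. This is coupled with 17 under Me3SiOSO2CF3 as in step 10 to give the 8-bromo dimer F2. Hydrogenolysis over Pd(OH)2/C in the presence of Et3N should remove the bromine together with the benzyl groups, and the route comes back at 19.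

3. Step 6. Under protic acid the C4 cation may lose the C3 proton, close a methylene acetal between O3 and O4, or alkylate another molecule before the MOM group has been cleaved. Fallback: change the leaving group to a thioether formed under fast Lewis-acid conditions. Setting out from 11, ZnBr2 and propane-1-thiol in CH2Cl2 at 0 °C should cleave the MOM ether within minutes while the thiol traps the C4 cation, giving the 4β-propylsulfanyl alcohol F3. Esterification with 13 (EDC·HCl, DMAP) gives the thioether gallate F4. Thiophilic activation with AgBF4 in THF in the presence of 17 should then form the interflavan bond, and the route comes back at 18.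

**Further compounds**
F0 | step 4 | none | none
F1 | step 10 | 8-bromo derivative of 14: (2R,3R,4S)-5,7-bis(benzyloxy)-8-bromo-4-methoxy-2-[3,4,5-tris(benzyloxy)phenyl]chroman-3-yl 3,4,5-tris(benzyloxy)benzoate | O=C(O[C@@H]1[C@@H](OC)c2c(OCc3ccccc3)cc(OCc3ccccc3)c(Br)c2O[C@@H]1c1cc(OCc2ccccc2)c(OCc2ccccc2)c(OCc2ccccc2)c1)c1cc(OCc2ccccc2)c(OCc2ccccc2)c(OCc2ccccc2)c1
F2 | step 10 | 8-bromo derivative of 18 (bromine on C8 of the upper unit; configuration as in 18) | O=C(O[C@@H]1[C@@H](c2c(OCc3ccccc3)cc(OCc3ccccc3)c3c2O[C@H](c2cc(OCc4ccccc4)c(OCc4ccccc4)c(OCc4ccccc4)c2)[C@H](OC(=O)c2cc(OCc4ccccc4)c(OCc4ccccc4)c(OCc4ccccc4)c2)C3)c2c(OCc3ccccc3)cc(OCc3ccccc3)c(Br)c2O[C@@H]1c1cc(OCc2ccccc2)c(OCc2ccccc2)c(OCc2ccccc2)c1)c1cc(OCc2ccccc2)c(OCc2ccccc2)c(OCc2ccccc2)c1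
F3 | step 6 | (2R,3S,4S)-5,7-bis(benzyloxy)-4-(propylsulfanyl)-2-[3,4,5-tris(benzyloxy)phenyl]chroman-3-ol | O[C@@H]1[C@@H](SCCC)c2c(OCc3ccccc3)cc(OCc3ccccc3)cc2O[C@@H]1c1cc(OCc2ccccc2)c(OCc2ccccc2)c(OCc2ccccc2)c1
F4 | step 6 | (2R,3S,4S)-5,7-bis(benzyloxy)-4-(propylsulfanyl)-2-[3,4,5-tris(benzyloxy)phenyl]chroman-3-yl 3,4,5-tris(benzyloxy)benzoate | O=C(O[C@@H]1[C@@H](SCCC)c2c(OCc3ccccc3)cc(OCc3ccccc3)cc2O[C@@H]1c1cc(OCc2ccccc2)c(OCc2ccccc2)c(OCc2ccccc2)c1)c1cc(OCc2ccccc2)c(OCc2ccccc2)c(OCc2ccccc2)c1
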